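The quinone ring (C1 = carbonyl beside the chain carbon, C2–OH, C3–CH3, C4 = carbonyl, C5–OH, C6–henicosyl) is disconnected at C4–C5. Carbons C1–C4, each with its oxygen and C3 with its methyl, map onto a methylated squarate four-ring; C5 and C6 map onto a vinyl group whose inner carbon C6 carries the chain and is bonded to C1. The key step exploits this. Its precursor, a 4-hydroxy-3-isopropoxy-2-methylcyclobutenone with a tricos-1-en-2-yl group on the carbinol carbon, comes from diisopropyl squarate, methyllithium and a C23 alkenyllithium. One thermolysis breaks the strained C4–C1 bond and forms C4–C5, giving the aromatic six-ring with methyl and chain para; only the C5 oxygen is added later.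

Key step: step 4

Remark: the target is achiral and its two 2,5-dihydroxy-1,4-benzoquinone tautomers are the same compound; compound 10 is the only chiral isolated compound and is made and used as the racemate. Ring positions C1–C6 are used as defined above throughout.

Step 1
Reactants: 1 diisopropyl squarate; 2 methyllithium
Product: 4 3-isopropoxy-4-methylcyclobut-3-ene-1,2-dione, via 4-hydroxy-2,3-diisopropoxy-4-methylcyclobut-2-en-1-one 3 (not isolated)
Conditions: MeLi (1.05 equiv), THF, −78 °C; aq. HCl quench; then 12 M HCl (cat.), CH2Cl2, rt
Reagents that add atoms: none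
Why: 1,2-addition of an organolithium to one carbonyl of a squarate diester, followed by acid-catalysed ionisation of the tertiary alcohol and collapse of the resulting oxocarbenium ion with loss of isopropanol, is the standard entry to 3-alkoxy-4-alkylcyclobutenediones; the carbinol centre of 3 is racemic and is erased when 4 forms.

Step 2
Reactants: 5 1-bromoicosane; 6 2,3-dibromopropene
Product: 8 2-bromotricos-1-ene, via icosylmagnesium bromide 7 (not isolated)
Conditions: Mg, THF, 45 °C; then 6 (1.3 equiv), CuI (5 mol %), THF, 0 °C → rt
Reagents that add atoms: none
Why: Grignard formation and copper-catalysed allylic substitution on 2,3-dibromopropene should give the 2-bromo-1-alkene, because direct and allylically transposed displacement lead to the same product and the vinylic bromide does not react.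

Step 3
Reactants: 8 2-bromotricos-1-ene; 4 3-isopropoxy-4-methylcyclobut-3-ene-1,2-dione
Product: 10 racemic 4-hydroxy-3-isopropoxy-2-methyl-4-(tricos-1-en-2-yl)cyclobut-2-en-1-one, via tricos-1-en-2-yllithium 9 (not isolated)
Conditions: t-BuLi (2.0 equiv per 8), THF/Et2O, −78 °C (8 added slowly as a THF solution); then 4, THF, −78 °C; aq. NH4Cl
Reagents that add atoms: none
Why: bromine–lithium exchange gives the alkenyllithium, which should add 1,2 to the carbonyl flanked by the isopropoxy-bearing carbon, since the other carbonyl is deactivated as the vinylogous ester carbonyl; the new quaternary carbinol centre forms as a racemate, which does not matter because it becomes sp2 in step 4.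

Step 4
Reactants: 10 racemic 4-hydroxy-3-isopropoxy-2-methyl-4-(tricos-1-en-2-yl)cyclobut-2-en-1-one
Product: 11 5-henicosyl-3-isopropoxy-2-methylbenzene-1,4-diol
Conditions: p-xylene (degassed, dilute), reflux (138 °C), argon
Reagents that add atoms: none
Why: Heating should open the cyclobutenone by 4π conrotatory cleavage of the bond between the carbonyl carbon and the carbinol carbon (C4–C1), giving a vinylketene conjugated with the 1,1-disubstituted alkene. The ketene carbon C4 then bonds to the terminal CH2 (C5) in a thermally allowed disrotatory 6π electrocyclisation, which closes the six-membered ring as a cyclohexa-2,4-dienone that enolises to the aromatic hydroquinone 11. This is the established thermal ring expansion of squarate-derived 4-alkenyl-4-hydroxycyclobutenones. No stereocentre is created, and the racemic carbinol centre of 10 is destroyed. The step needs torquoselective opening: the hydroxyl group, as the donor on the carbinol carbon, rotates outward, so the alkenyl group turns inward, cis to the ketene, and cyclises instead of the hydroxyl trapping the ketene as a butenolide. Regiochemistry is fixed beforehand by the order of substituents around the four-ring, so the chain ends up para to the methyl group with C5 as the only ring C–H.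

Step 5
Reactants: 11 5-henicosyl-3-isopropoxy-2-methylbenzene-1,4-diol
Product: 12 5-henicosyl-3-isopropoxy-2-methyl-1,4-benzoquinone
Conditions: Ag2O (2 equiv), Na2SO4, toluene, rt
Reagents that add atoms: none
Why: two-electron oxidation of a hydroquinone to the para-quinone by Ag2O under neutral anhydrous conditions should leave the isopropyl vinylogous ester and the alkyl chain untouched.

Step 6
Reactants: 12 5-henicosyl-3-isopropoxy-2-methyl-1,4-benzoquinone
Product: 13 3-henicosyl-5-isopropoxy-6-methylbenzene-1,2,4-triyl triacetate
Conditions: Ac2O, CF3SO3H (cat.), rt → 40 °C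
Reagents that add atoms: acetic anhydride, CC(=O)OC(C)=O
Why: Thiele–Winter acetoxylation, in which acid-activated conjugate addition of acetate at C5 (the only ring C–H, β to the C1 carbonyl, which is more electrophilic than the vinylogous ester carbonyl C4) is followed by enolisation and acetylation of all three phenols; a strong acid catalyst is chosen because trisubstituted quinones react slowly.

Step 7
Reactants: 13 3-henicosyl-5-isopropoxy-6-methylbenzene-1,2,4-triyl triacetate
Product: 16 2-henicosyl-3,6-dihydroxy-5-methyl-1,4-benzoquinone (the target), via 3-henicosyl-5-isopropoxy-6-methylbenzene-1,2,4-triol 14 (not isolated), via 2-henicosyl-3-hydroxy-6-isopropoxy-5-methyl-1,4-benzoquinone 15 (not isolated)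
Conditions: NaOH (2 M aq), i-PrOH/THF, air, rt → 60 °C; then aq. HCl to pH 1
Reagents that add atoms: sodium hydroxide, [Na+].[OH-]
Why: saponification of the three aryl acetates gives the hydroxyhydroquinone, which air should oxidise in alkali to the hydroxyquinone, and hydroxide then displaces isopropoxide at C2 by addition–elimination (vinylogous ester saponification) to give the dianion of the target, protonated on acidification; material that lost its isopropyl group in step 6 would converge on the same product.

Compound list
1 | diisopropyl squarate (3,4-diisopropoxycyclobut-3-ene-1,2-dione) | CC(C)OC1=C(OC(C)C)C(=O)C1=O | starting material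
2 | methyllithium | [Li]C | starting material
3 | 4-hydroxy-2,3-diisopropoxy-4-methylcyclobut-2-en-1-one (racemic) | CC1(O)C(OC(C)C)=C(OC(C)C)C1=O | intermediate
4 | 3-isopropoxy-4-methylcyclobut-3-ene-1,2-dione | CC1=C(OC(C)C)C(=O)C1=O | intermediate
5 | 1-bromoicosane | CCCCCCCCCCCCCCCCCCCCBr | starting material
6 | 2,3-dibromopropene | C=C(Br)CBr | starting material
7 | icosylmagnesium bromide | CCCCCCCCCCCCCCCCCCCC[Mg]Br | intermediate
8 | 2-bromotricos-1-ene | CCCCCCCCCCCCCCCCCCCCCC(Br)=C | intermediate
9 | tricos-1-en-2-yllithium | CCCCCCCCCCCCCCCCCCCCCC([Li])=C | intermediate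
10 | 4-hydroxy-3-isopropoxy-2-methyl-4-(tricos-1-en-2-yl)cyclobut-2-en-1-one (racemic) | CCCCCCCCCCCCCCCCCCCCCC(=C)C1(O)C(OC(C)C)=C(C)C1=O | intermediate
11 | 5-henicosyl-3-isopropoxy-2-methylbenzene-1,4-diol | CCCCCCCCCCCCCCCCCCCCCc1cc(O)c(C)c(OC(C)C)c1O | intermediate
12 | 5-henicosyl-3-isopropoxy-2-methyl-1,4-benzoquinone | CCCCCCCCCCCCCCCCCCCCCC1=CC(=O)C(C)=C(OC(C)C)C1=O | intermediate
13 | 3-henicosyl-5-isopropoxy-6-methylbenzene-1,2,4-triyl triacetate | CCCCCCCCCCCCCCCCCCCCCc1c(OC(C)=O)c(OC(C)C)c(C)c(OC(C)=O)c1OC(C)=O | intermediate
14 | 3-henicosyl-5-isopropoxy-6-methylbenzene-1,2,4-triol | CCCCCCCCCCCCCCCCCCCCCc1c(O)c(OC(C)C)c(C)c(O)c1O | intermediate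
15 | 2-henicosyl-3-hydroxy-6-isopropoxy-5-methyl-1,4-benzoquinone | CCCCCCCCCCCCCCCCCCCCCC1=C(O)C(=O)C(C)=C(OC(C)C)C1=O | intermediate
16 | 2-henicosyl-3,6-dihydroxy-5-methyl-1,4-benzoquinone (2,5-dihydroxy-3-henicosyl-6-methylcyclohexa-2,5-diene-1,4-dione) | CCCCCCCCCCCCCCCCCCCCCC1=C(O)C(=O)C(C)=C(O)C1=O | target

Total step count: 7.
Longest linear sequence: 6 steps (1-bromoicosane 5 to 16 through steps 2–7; the squarate branch, steps 1 and 3–7, is equally long).

Steps most likely to fail

1. Step 6. Conjugate addition of acetate to a crowded, donor-substituted quinone may be too slow, so that acid-induced decomposition or exchange of the alkoxy group competes. Partial loss of the isopropyl group alone is harmless, since step 7 unmasks that oxygen anyway. Fallback: setting out from quinone 12, the C5=C6 double bond would be epoxidised with alkaline hydrogen peroxide (30 % H2O2, Na2CO3, aqueous dioxane, 0 °C; Weitz–Scheffer epoxidation). This should select the electron-poorer enone over the isopropoxy-substituted one and give racemic 1-henicosyl-3-isopropoxy-4-methyl-7-oxabicyclo[4.1.0]hept-3-ene-2,5-dione F1. Acid-promoted opening of the epoxide with enolisation (H2SO4 in AcOH, rt), the isomerisation known for 2,3-epoxy-1,4-naphthoquinones, should then give hydroxyquinone 15. There the route is rejoined, and the aqueous NaOH of step 7 completes the conversion to 16 without any need for air.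

2. Step 7. Peroxide generated during alkaline autoxidation may degrade the ring, or displacement of isopropoxide from the hydroxyquinone anion may stall. Fallback: setting out from triacetate 13, BCl3 (CH2Cl2, −78 → 0 °C) would cleave the aryl isopropyl ether at the arene oxidation level to give 3-henicosyl-5-hydroxy-6-methylbenzene-1,2,4-triyl triacetate F2. Methanolysis of the acetates under argon (HCl, MeOH, reflux) should give 3-henicosyl-6-methylbenzene-1,2,4,5-tetrol F3. Oxidation with aqueous FeCl3 at acidic pH then returns directly to target 16, with neither alkaline oxygen nor a displacement on the quinone.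

3. Step 3. The waxy bromide may precipitate at −78 °C and leave the bromine–lithium exchange incomplete, and the strongly basic lithium reagent may attack the vinylogous ester carbonyl or displace the isopropoxy group. Fallback: setting out from bromide 8, magnesium insertion in refluxing THF would give tricos-1-en-2-ylmagnesium bromide F4. This milder nucleophile stays in solution at −20 to 0 °C and is added to dione 4 (THF, then aq. NH4Cl), rejoining the route at 10.

Further compounds
F1 | step 6 | 1-henicosyl-3-isopropoxy-4-methyl-7-oxabicyclo[4.1.0]hept-3-ene-2,5-dione (racemic, cis-fused epoxide of 12) | CCCCCCCCCCCCCCCCCCCCCC12OC1C(=O)C(C)=C(OC(C)C)C2=O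
F2 | step 7 | 3-henicosyl-5-hydroxy-6-methylbenzene-1,2,4-triyl triacetate | CCCCCCCCCCCCCCCCCCCCCc1c(OC(C)=O)c(O)c(C)c(OC(C)=O)c1OC(C)=O
F3 | step 7 | 3-henicosyl-6-methylbenzene-1,2,4,5-tetrol | CCCCCCCCCCCCCCCCCCCCCc1c(O)c(O)c(C)c(O)c1O
F4 | step 3 | tricos-1-en-2-ylmagnesium bromide | CCCCCCCCCCCCCCCCCCCCCC(=C)[Mg]Br
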